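**Assumption:** the target has no stereocentre (it is achiral), so no enantiomer has to be selected; the route only has to deliver the constitution Brc1ccc2c(Br)c(Br)[nH]c2c1.

**Retrosynthetic overview**
- The C2–Br and C3–Br bonds are disconnected last: both come from electrophilic bromination of 6-bromo-1H-indole, the more nucleophilic C3 first, then C2.
- 6-Bromoindole comes from 6-bromoindole-2-carboxylic acid by decarboxylation; the acid comes from its ethyl ester.
- The pyrrole ring (the only ring formed) is closed by reductive cyclisation of an o-nitrophenylpyruvate (Reissert indole synthesis).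
- The key C–C bond (benzylic CH2–C(=O)) is made by an intermolecular Claisen condensation of 4-bromo-2-nitrotoluene with diethyl oxalate; the benzene ring with its bromine at the future C6 is bought.

**Route**

Step 1
Reactants: 1 4-bromo-2-nitrotoluene; 2 diethyl oxalate
Product: 4 ethyl 3-(4-bromo-2-nitrophenyl)-2-oxopropanoate, via potassium enolate 3 (not isolated)
Conditions: KOEt (1.1 equiv), 2 (1.2 equiv), Et2O/EtOH, 0 °C to rt, 24 h; then 1 M HCl
Reagents that add atoms: none
Why: The benzylic CH3, acidified by the ortho-nitro (and para-bromo) group, is deprotonated and acylated by the non-enolisable diethyl oxalate in a crossed Claisen condensation (first stage of the Reissert indole synthesis); precipitation of the stable potassium enolate drives the equilibrium.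

Step 2
Reactants: 4 ethyl 3-(4-bromo-2-nitrophenyl)-2-oxopropanoate
Product: 6 ethyl 6-bromo-1H-indole-2-carboxylate, via amino keto ester 5 (not isolated)
Conditions: Fe powder (5 equiv), AcOH/EtOH, 85 °C
Reagents that add atoms: none
Why: Dissolving-metal nitro reduction (Fe/AcOH leaves the aryl bromide untouched, unlike H2/Pd) gives the aniline, which condenses with the adjacent ketone and aromatises by loss of water (Reissert reductive cyclisation).

Step 3
Reactants: 6 ethyl 6-bromo-1H-indole-2-carboxylate
Product: 8 6-bromo-1H-indole-2-carboxylic acid, via sodium carboxylate 7 (not isolated)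
Conditions: NaOH (3 equiv), EtOH/H2O, reflux; then 2 M HCl to pH 2
Reagents that add atoms: sodium hydroxide, [Na+].[OH-]
Why: Simple ester saponification; the indole NH and the aryl bromide are inert to aqueous hydroxide, and the acid precipitates on acidification.

Step 4
Reactants: 8 6-bromo-1H-indole-2-carboxylic acid
Product: 9 6-bromo-1H-indole
Conditions: Cu powder (cat.), quinoline, 210 °C, N2, until CO2 evolution stops
Reagents that add atoms: none
Why: Copper-catalysed thermal protodecarboxylation of an indole-2-carboxylic acid, the standard last stage of the Reissert sequence; the C6–Br bond tolerates catalytic Cu in quinoline on this time scale.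

Step 5
Reactants: 9 6-bromo-1H-indole
Product: 11 2,3,6-tribromo-1H-indole, via 3,6-dibromo-1H-indole 10 (not isolated)
Conditions: NBS (1.0 equiv), THF, −78 °C to 0 °C, dark; then NBS (1.05 equiv), 0 °C to rt; work-up cold with aq. Na2S2O3/NaHCO3, quick chromatography, store cold
Reagents that add atoms: N-bromosuccinimide, O=C1CCC(=O)N1Br
Why: Electrophilic aromatic bromination occurs first at the most nucleophilic C3; the second equivalent then brominates C2, the remaining pyrrole position, in preference to the benzo ring already deactivated by the 6-bromine.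

**Compound list**
1 | 4-bromo-2-nitrotoluene (4-bromo-1-methyl-2-nitrobenzene) | Cc1ccc(Br)cc1[N+](=O)[O-] | starting material
2 | diethyl oxalate | CCOC(=O)C(=O)OCC | starting material
3 | potassium (Z)-enolate of ethyl 3-(4-bromo-2-nitrophenyl)-2-oxopropanoate (geometry drawn as Z, of no consequence) | CCOC(=O)/C([O-])=C/c1ccc(Br)cc1[N+](=O)[O-].[K+] | intermediate
4 | ethyl 3-(4-bromo-2-nitrophenyl)-2-oxopropanoate | CCOC(=O)C(=O)Cc1ccc(Br)cc1[N+](=O)[O-] | intermediate
5 | ethyl 3-(2-amino-4-bromophenyl)-2-oxopropanoate | CCOC(=O)C(=O)Cc1ccc(Br)cc1N | intermediate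
6 | ethyl 6-bromo-1H-indole-2-carboxylate | CCOC(=O)c1cc2ccc(Br)cc2[nH]1 | intermediate
7 | sodium 6-bromo-1H-indole-2-carboxylate | [Na+].[O-]C(=O)c1cc2ccc(Br)cc2[nH]1 | intermediate
8 | 6-bromo-1H-indole-2-carboxylic acid | OC(=O)c1cc2ccc(Br)cc2[nH]1 | intermediate
9 | 6-bromo-1H-indole | Brc1ccc2cc[nH]c2c1 | intermediate
10 | 3,6-dibromo-1H-indole | Brc1ccc2c(Br)c[nH]c2c1 | intermediate
11 | 2,3,6-tribromo-1H-indole | Brc1ccc2c(Br)c(Br)[nH]c2c1 | target

**Totals:** 5 steps; longest linear sequence 5 steps.

**Steps most likely to fail, with fallbacks**

Step 5 (double bromination of the free NH indole; risk of over-bromination, oxidation to oxindole-type products and decomposition of the sensitive 2,3-dibromoindole). The fallback sets out from compound 9 and introduces the two bromines one at a time on an N-protected indole. Compound 9 is sulfonylated (NaH, PhSO2Cl, DMF, 0 °C) to 6-bromo-1-(phenylsulfonyl)-1H-indole F1. This is lithiated selectively at C2 with LDA in THF at −78 °C (LDA does not exchange the aryl bromide) and quenched with 1,2-dibromo-1,1,2,2-tetrachloroethane to give 2,6-dibromo-1-(phenylsulfonyl)-1H-indole F2. Electrophilic bromination at C3 (Br2, AcOH/CH2Cl2, rt) gives 2,3,6-tribromo-1-(phenylsulfonyl)-1H-indole F3. Mild cleavage of the sulfonamide (K2CO3, MeOH/THF/H2O, rt) returns to the route at the target, compound 11.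

Step 4 (high-temperature Cu/quinoline decarboxylation in the presence of an aryl bromide; risk of tar and partial C–Br loss). The fallback sets out from compound 8 and avoids protodecarboxylation altogether by using the carboxyl group as the leaving group for the C2 bromine. NBS (1 equiv, DMF, 0 °C) brominates C3 to give 3,6-dibromo-1H-indole-2-carboxylic acid F4. A second equivalent of NBS with NaHCO3 (DMF, 0 °C to rt) effects ipso-bromodecarboxylation at C2, coming back to the route directly at compound 11.

Step 1 (Claisen condensation; needs dry, active alkoxide and can stall or give low conversion). The fallback sets out from compound 1 and replaces the oxalate condensation by a Leimgruber–Batcho sequence. Heating 1 with N,N-dimethylformamide dimethyl acetal in DMF at 110 °C gives (E)-2-(4-bromo-2-nitrophenyl)-N,N-dimethylethenamine F5. Reductive cyclisation with Fe/AcOH (or aqueous TiCl3/NH4OAc) at 80 °C gives the indole with loss of dimethylamine, rejoining the route at compound 9.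

**Further compounds**
F1 | step 5 | 6-bromo-1-(phenylsulfonyl)-1H-indole | Brc1ccc2ccn(S(=O)(=O)c3ccccc3)c2c1
F2 | step 5 | 2,6-dibromo-1-(phenylsulfonyl)-1H-indole | Brc1ccc2cc(Br)n(S(=O)(=O)c3ccccc3)c2c1
F3 | step 5 | 2,3,6-tribromo-1-(phenylsulfonyl)-1H-indole | Brc1ccc2c(Br)c(Br)n(S(=O)(=O)c3ccccc3)c2c1
F4 | step 4 | 3,6-dibromo-1H-indole-2-carboxylic acid | OC(=O)c1[nH]c2cc(Br)ccc2c1Br
F5 | step 1 | (E)-2-(4-bromo-2-nitrophenyl)-N,N-dimethylethenamine | CN(C)/C=C/c1ccc(Br)cc1[N+](=O)[O-]
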